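## The problem

The target is a 2,3-cis flavan-3-ol: a chroman in which ring A is fused to the pyran ring C through C4a and C8a, with a 3,5-dihydroxy-4-methoxyphenyl ring B on C2 and a galloyl ester on the C3 oxygen. Its only stereocentres, C2 and C3, are adjacent and both R. Either one must set the other or both must come from one asymmetric event. The cis arrangement is the less stable one, so it cannot be reached by equilibration at the benzylic C2. Seven phenols (two on ring A, two on ring B, three on the gallate) must be carried masked and released together, while the single methyl ether at C4' has to be placed on a symmetrical pyrogallol unit at the outset. The free compound is sensitive to base (ester cleavage, acyl migration, ring opening at C2, autoxidation of the pyrogallol units), and the electron-rich benzylic C2–O1 bond is sensitive to strong acid, so the final operations must be neutral. The feature exploited here is ring A itself: a benzene with oxygen on C5, C7 and C8a and one carbon substituent, C4, on C4a between two oxygen-bearing carbons. A vinylketene–siloxyalkyne benzannulation writes exactly this 2-alkylphloroglucinol pattern, taking C4a and C8a from an ynol ether and C5 to C8 from a four-carbon ketene, so ring A can be grown onto a finished, stereodefined C2–C3–C4 chain.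

## Retrosynthesis

**Benzyl ethers and ester.** Target 31 is traced to its hepta-O-benzyl derivative 30, so that one neutral hydrogenolysis frees all phenols. Cutting the C3 oxygen–acyl bond of 30 gives flavan-3-ol 28 and 3,4,5-tris(benzyloxy)benzoic acid 29. Carrying the ester earlier is rejected because it would not survive acetylide chemistry or fluoride and could migrate to the C2 oxygen. The forward step must acylate a hindered secondary alcohol, for which carbodiimide/DMAP activation suffices.

**O1–C2.** Alcohol 28 comes from its methoxymethyl ether 27, and ring C of 27 is opened at O1–C2 to the phenolic diol derivative 26. Cutting O1–C8a instead would require a halogen on ring A and a metal-catalysed C–O coupling. An acid-mediated closure would give the trans ring. With the O1–C2 cut, a Mitsunobu reaction closes the ring with inversion at C2. The cis chroman therefore requires the erythro chain (1S,2R in 26). The C3 oxygen is masked as the acetal so that only the benzylic hydroxyl is activated.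

**Ring A oxygens.** Compound 26 is reached from 25 by fluoride removal of two silyl ethers, and 25 from phenol 24 by benzylation of the C5 hydroxyl. In 24 the three ring A oxygens are already distinct (free OH at C5, benzyl ether at C7, silyl ether at C8a), so no selective protection of a symmetrical arene is needed.

**Ring A.** Phenol 24 is cut at C4a–C5, C8–C8a and C5–C6 into siloxyalkyne 17 and 3-(benzyloxy)cyclobut-2-en-1-one 19. The neighbouring option, opening an epoxide with a metallated trioxygenated arene, needs a desymmetrised, halogenated phloroglucinol unit and an organometallic flanked by two oxygens. The annulation instead uses two simple open-chain partners under neutral thermal conditions. The forward reaction must be regiospecific and must leave the acetal, the silyl ethers and both stereocentres alone.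

**Ynol ether and C4–C4a.** Siloxyalkyne 17 is traced to terminal alkyne 14 by cutting the C8a–O bond (oxygenation of the acetylide, then O-silylation). Alkyne 14 comes via 13 and 12 from epoxide 9 and ethynyltrimethylsilane 10 by cutting C4–C4a. Opening a terminal epoxide at its CH2 group touches neither stereocentre. Propargylating an α-oxygenated aldehyde would instead create C3 with uncertain diastereoselectivity.

**C2 and C3.** Silyl ether 9 comes from epoxy alcohol 8, and 8 from racemic allylic alcohol 7 by a Sharpless kinetic resolution. That single event selects the C2 configuration and creates C3 in the erythro sense. Asymmetric dihydroxylation of an E-alkene would give the threo chain, which needs either retention at C2 or a later inversion at C3. Alcohol 7 is cut at C2–C3 into aldehyde 5 and vinylmagnesium bromide 6.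

**Ring B and the four-carbon partner.** Aldehyde 5 is reached from methyl gallate 1 through 2, 3 and 4. The 4-O-methyl group is placed first, using the higher acidity of the hydroxyl para to the ester. Cyclobutenone 19 comes from commercial 3-ethoxycyclobut-2-en-1-one 18 by alkoxy exchange.

## Roads not taken

**Alternative 1:** Ring C is closed last across C3=C4 by ring-closing metathesis.
- Cut: the C3=C4 bond of 2H-chromene A2 is removed, leaving diene A1. In A1, O1 links a 2-vinyl ring A to the benzylic C2, and C2 carries a 1-(galloyloxy)vinyl group.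
- Forward: RuCl2(H2IMes)(PCy3)(=CHPh), the second-generation Grubbs catalyst, would join the styrene carbon to the enol ester carbon. Hydrogenation over palladium would then add hydrogen to C3=C4 from the face away from the C2 aryl group, setting C3 cis to C2, and remove all benzyl groups in the same flask.
- Merits: the gallate is in place from the start, only C2 must be set by asymmetric synthesis, and the endgame is one operation.
- Weak points:
  - A1 requires an enol ester formed toward the terminal carbon of an α-aryloxy ketone, although the benzylic, oxygen-bearing C2–H is the more acidic position. Enolisation there destroys the only stereocentre.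
  - C2 in A1 and A2 is at once benzylic, allylic and bonded to an aryloxy leaving group. Ionisation, aromatic Claisen rearrangement toward C8 on heating, and hydrogenolysis of C2–O1 in the last step all threaten it.
  - Metathesis of a 1,1-disubstituted enol ester to a trisubstituted electron-rich olefin is slow.
- Comparison: in step count this road is clearly shorter. The chosen plan sets against it that both stereocentres are fixed by reagent control on carbons that are never enolisable or allylic afterwards.

**Alternative 2:** Ring C is closed at O1–C8a by palladium-catalysed aryl etherification.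
- Cut: O1–C8a of chroman A4 (identical in structure with 27), leaving the threo bromo alcohol A3.
- Forward: Pd(OAc)2 with 2-(di-tert-butylphosphino)-1,1'-binaphthyl and Cs2CO3 would couple the C2 hydroxyl with the ring A bromide, with retention at C2.
- Merits: C2 never undergoes substitution, so there is no risk of ionisation at the electron-rich benzylic carbon. The threo chain of A3 is available by catalytic asymmetric dihydroxylation of the corresponding E-alkene, which uses all of the material, not half of it. Ring A is bought, not built.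
- Weak points: the bromide sits between two ortho substituents on a very electron-rich ring, so oxidative addition to zerovalent palladium is slow. The palladium alkoxide of a secondary benzylic alcohol has a β-hydrogen, and β-hydride elimination would give an aryl ketone and a debrominated arene. The two hydroxyls of the diol and the positions of the ring A precursor must also be differentiated.
- Comparison: in length and in use of material this road is at least as good as the chosen one, probably better. The chosen plan sets against it a metal-free ring closure by a substitution of broad scope, and a ring A that arrives with C5, C7 and C8a oxygens already differentiated and without any halogenation.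

**Alternative 3:** Ring A is folded from a 2-pyrone.
- Cut: the C4a–C8a bond of resorcinol A6, traced to pyrone A5, a 4-benzyloxy-2-pyrone whose C6 carries the chain through C4a.
- Forward: LiN(i-Pr)2 or KN(SiMe3)2 would deprotonate C4a. The ring would open to a dienylketene enolate, and C4a would attack the former lactone carbonyl to give A6 with free hydroxyls at C5 and C8a.
- Merits: inexpensive reagents, no heating, and no ynol ether. The two free phenols of A6 are equivalent toward ring C closure, so no differentiation is needed.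
- Weak points: the anion of a 6-alkylpyrone is a stabilised extended enolate that is normally alkylated without ring opening. The opening would need a warm, strongly basic solution, in which attack of the base on the lactone and deprotonation of the benzyl ether compete. The rearrangement lacks close precedent.
- Comparison: the length is similar and the reagents are cheaper. The chosen plan sets against it a key step of a known reaction type that runs under neutral conditions.

Key step: step 13

Remark on the chemistry: flavan numbering (O1, C2, C3, C4, C4a, C5 to C8, C8a) is used for all open-chain intermediates, and 3,4,5-tris(benzyloxy)benzoic acid 29 is assumed to be purchased (otherwise two steps from gallic acid).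

## Steps

Step 1
Reactants: 1 methyl gallate
Product: 2 methyl 3,5-dihydroxy-4-methoxybenzoate
Conditions: MeI (1.05 equiv), Li2CO3, DMF, 40 °C
Reagents that add atoms: iodomethane CI
Why: Williamson etherification; the hydroxyl para to the ester is the most acidic, so a weak base and one equivalent of MeI should alkylate it selectively.

Step 2
Reactants: 2 methyl 3,5-dihydroxy-4-methoxybenzoate
Product: 3 methyl 3,5-bis(benzyloxy)-4-methoxybenzoate
Conditions: BnBr, K2CO3, DMF, 60 °C
Reagents that add atoms: benzyl bromide BrCc1ccccc1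
Why: Williamson etherification of both remaining phenols.

Step 3
Reactants: 3 methyl 3,5-bis(benzyloxy)-4-methoxybenzoate
Product: 4 [3,5-bis(benzyloxy)-4-methoxyphenyl]methanol
Conditions: LiAlH4, THF, 0 °C
Reagents that add atoms: none
Why: Hydride reduction of the ester to the benzylic alcohol; aryl ethers are inert.

Step 4
Reactants: 4 [3,5-bis(benzyloxy)-4-methoxyphenyl]methanol
Product: 5 3,5-bis(benzyloxy)-4-methoxybenzaldehyde
Conditions: MnO2, CH2Cl2, rt
Reagents that add atoms: none
Why: Selective oxidation of a benzylic alcohol by MnO2, which stops at the aldehyde.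

Step 5
Reactants: 5 3,5-bis(benzyloxy)-4-methoxybenzaldehyde; 6 vinylmagnesium bromide
Product: 7 rac-1-[3,5-bis(benzyloxy)-4-methoxyphenyl]prop-2-en-1-ol
Conditions: THF, 0 °C; aq. NH4Cl
Reagents that add atoms: none
Why: Grignard addition to the aldehyde forms the C2–C3 bond and gives the racemic aryl vinyl carbinol needed for resolution.

Step 6
Reactants: 7 rac-1-[3,5-bis(benzyloxy)-4-methoxyphenyl]prop-2-en-1-ol
Product: 8 (S)-[3,5-bis(benzyloxy)-4-methoxyphenyl][(R)-oxiran-2-yl]methanol
Conditions: Ti(Oi-Pr)4 (cat.), L-(+)-DIPT, t-BuOOH (0.45 equiv), 4 Å MS, CH2Cl2, −20 °C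
Reagents that add atoms: tert-butyl hydroperoxide CC(C)(C)OO
Why: Sharpless kinetic resolution; with L-(+)-DIPT the (R)-carbinol is the fast-reacting enantiomer and is epoxidised on the face that gives the erythro epoxy alcohol, so the tartrate sets C2 by selection and C3 by oxygen delivery. Conversion is kept below half so that the product is harvested enantiomerically enriched.

Step 7
Reactants: 8 (S)-[3,5-bis(benzyloxy)-4-methoxyphenyl][(R)-oxiran-2-yl]methanol
Product: 9 tert-butyl{(S)-[3,5-bis(benzyloxy)-4-methoxyphenyl][(R)-oxiran-2-yl]methoxy}dimethylsilane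
Conditions: TBSCl, imidazole, DMF, rt
Reagents that add atoms: tert-butyldimethylsilyl chloride CC(C)(C)[Si](C)(C)Cl
Why: Silylation of the secondary alcohol under mildly basic conditions that leave the epoxide untouched.

Step 8
Reactants: 9 tert-butyl{(S)-[3,5-bis(benzyloxy)-4-methoxyphenyl][(R)-oxiran-2-yl]methoxy}dimethylsilane; 10 ethynyltrimethylsilane
Product: 12 (1S,2R)-1-[3,5-bis(benzyloxy)-4-methoxyphenyl]-1-[(tert-butyldimethylsilyl)oxy]-5-(trimethylsilyl)pent-4-yn-2-ol, via lithium (trimethylsilyl)acetylide 11 (not isolated)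
Conditions: 10, n-BuLi, THF, −78 °C; BF3·OEt2, then 9, −78 °C
Reagents that add atoms: none
Why: Yamaguchi–Hirao alkynylation; the BF3-activated terminal epoxide is opened at its CH2 carbon, forming C4–C4a without touching C3. The low temperature and boron-bound alkoxide should suppress 1,2-silyl migration.

Step 9
Reactants: 12 (1S,2R)-1-[3,5-bis(benzyloxy)-4-methoxyphenyl]-1-[(tert-butyldimethylsilyl)oxy]-5-(trimethylsilyl)pent-4-yn-2-ol
Product: 13 tert-butyl{[(1S,2R)-1-[3,5-bis(benzyloxy)-4-methoxyphenyl]-2-(methoxymethoxy)-5-(trimethylsilyl)pent-4-yn-1-yl]oxy}dimethylsilane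
Conditions: MOMCl, i-Pr2NEt, Bu4NI (cat.), CH2Cl2, 0 °C to rt
Reagents that add atoms: chloromethyl methyl ether COCCl
Why: Alkylation of the secondary alcohol to the acetal, which tolerates the base, heat and fluoride of the following steps.

Step 10
Reactants: 13 tert-butyl{[(1S,2R)-1-[3,5-bis(benzyloxy)-4-methoxyphenyl]-2-(methoxymethoxy)-5-(trimethylsilyl)pent-4-yn-1-yl]oxy}dimethylsilane
Product: 14 tert-butyl{[(1S,2R)-1-[3,5-bis(benzyloxy)-4-methoxyphenyl]-2-(methoxymethoxy)pent-4-yn-1-yl]oxy}dimethylsilane
Conditions: K2CO3, MeOH, rt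
Reagents that add atoms: none
Why: Methanolysis of the alkynyl C–Si bond; the oxygen-bound silyl group and the acetal are stable to carbonate in methanol.

Step 11
Reactants: 14 tert-butyl{[(1S,2R)-1-[3,5-bis(benzyloxy)-4-methoxyphenyl]-2-(methoxymethoxy)pent-4-yn-1-yl]oxy}dimethylsilane
Product: 17 {[(4R,5S)-5-[3,5-bis(benzyloxy)-4-methoxyphenyl]-5-[(tert-butyldimethylsilyl)oxy]-4-(methoxymethoxy)pent-1-yn-1-yl]oxy}triisopropylsilane, via chain lithium acetylide 15 (not isolated), via lithium ynolate 16 (not isolated)
Conditions: n-BuLi, THF, −78 °C; LiOOt-Bu (from t-BuOOH and LiN(SiMe3)2), −78 to 0 °C; i-Pr3SiOTf, −78 °C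
Reagents that add atoms: tert-butyl hydroperoxide CC(C)(C)OO; triisopropylsilyl trifluoromethanesulfonate CC(C)[Si](C(C)C)(C(C)C)OS(=O)(=O)C(F)(F)F
Why: Electrophilic oxygenation of a lithium acetylide by lithium tert-butyl peroxide gives the ynolate, which the bulky silyl triflate traps on oxygen; this is a known route from terminal alkynes to triisopropylsiloxyalkynes.

Step 12
Reactants: 18 3-ethoxycyclobut-2-en-1-one
Product: 19 3-(benzyloxy)cyclobut-2-en-1-one
Conditions: BnOH (3 equiv), camphorsulfonic acid (cat.), toluene, 40 °C, reduced pressure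
Reagents that add atoms: benzyl alcohol OCc1ccccc1
Why: Acid-catalysed alkoxy exchange of a vinylogous ester by addition–elimination at C3, driven by removal of ethanol; the temperature stays below that of electrocyclic ring opening.

Step 13
Reactants: 17 {[(4R,5S)-5-[3,5-bis(benzyloxy)-4-methoxyphenyl]-5-[(tert-butyldimethylsilyl)oxy]-4-(methoxymethoxy)pent-1-yn-1-yl]oxy}triisopropylsilane; 19 3-(benzyloxy)cyclobut-2-en-1-one
Product: 24 5-(benzyloxy)-2-[(2R,3S)-3-[3,5-bis(benzyloxy)-4-methoxyphenyl]-3-[(tert-butyldimethylsilyl)oxy]-2-(methoxymethoxy)propyl]-3-[(triisopropylsilyl)oxy]phenol, via 3-(benzyloxy)vinylketene 20 (not isolated), via 4-vinylcyclobutenone adduct 21 (not isolated), via dienylketene 22 (not isolated), via cyclohexadienone tautomer 23 (not isolated)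
Conditions: 19 (1.3 equiv), toluene, 80 °C, then 110 °C, sealed tube
Reagents that add atoms: none
Why: Danheiser benzannulation of a cyclobutenone with a siloxyalkyne, here in the less common variant with an alkoxy group on C3 of the four-membered ring. On heating, 19 opens reversibly (4π) to vinylketene 20; its electrophilic carbonyl carbon (future C5) bonds to the nucleophilic chain-bearing alkyne carbon (C4a) and its α-carbon (C8) to the siloxy carbon (C8a) in a [2+2] cycloaddition giving 21. A second 4π opening gives dienylketene 22, and ring A closes by thermal disrotatory 6π electrocyclisation at C5–C6 to dienone 23, which tautomerises to phenol 24. No stereocentre is formed; C2 and C3 are spectators, and their silyl and acetal groups survive because the medium is neutral and aprotic. The selectivity needed is regiochemical and is secured by the polarisation of the ynol ether, which places C4 between the free C5 hydroxyl and the silylated C8a oxygen and the benzyloxy group para to C4a. The absence of any free hydroxyl in 17 keeps the ketene from being intercepted before cycloaddition. A small excess of 19 compensates for ketene dimerisation.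

Step 14
Reactants: 24 5-(benzyloxy)-2-[(2R,3S)-3-[3,5-bis(benzyloxy)-4-methoxyphenyl]-3-[(tert-butyldimethylsilyl)oxy]-2-(methoxymethoxy)propyl]-3-[(triisopropylsilyl)oxy]phenol
Product: 25 tert-butyl{(1S,2R)-1-[3,5-bis(benzyloxy)-4-methoxyphenyl]-3-{2,4-bis(benzyloxy)-6-[(triisopropylsilyl)oxy]phenyl}-2-(methoxymethoxy)propoxy}dimethylsilane
Conditions: BnBr, K2CO3, Bu4NI (cat.), acetone, 50 °C
Reagents that add atoms: benzyl bromide BrCc1ccccc1
Why: Williamson etherification of the one free phenol under anhydrous carbonate conditions that the hindered aryl triisopropylsilyl ether should tolerate.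

Step 15
Reactants: 25 tert-butyl{(1S,2R)-1-[3,5-bis(benzyloxy)-4-methoxyphenyl]-3-{2,4-bis(benzyloxy)-6-[(triisopropylsilyl)oxy]phenyl}-2-(methoxymethoxy)propoxy}dimethylsilane
Product: 26 (1S,2R)-1-[3,5-bis(benzyloxy)-4-methoxyphenyl]-3-[2,4-bis(benzyloxy)-6-hydroxyphenyl]-2-(methoxymethoxy)propan-1-ol
Conditions: Bu4NF, THF, 0 °C to rt
Reagents that add atoms: none
Why: Fluoride cleaves both Si–O bonds, freeing the C8a phenol and the C2 hydroxyl; the acetal and benzyl ethers are inert.

Step 16
Reactants: 26 (1S,2R)-1-[3,5-bis(benzyloxy)-4-methoxyphenyl]-3-[2,4-bis(benzyloxy)-6-hydroxyphenyl]-2-(methoxymethoxy)propan-1-ol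
Product: 27 (2R,3R)-5,7-bis(benzyloxy)-2-[3,5-bis(benzyloxy)-4-methoxyphenyl]-3-(methoxymethoxy)chromane
Conditions: PPh3, DIAD, THF, 0 °C
Reagents that add atoms: none
Why: Intramolecular Mitsunobu etherification; the phenol displaces the activated benzylic oxygen in a 6-exo-tet SN2 closure with inversion at C2, which turns the erythro chain into the 2,3-cis chroman while C3 is untouched.

Step 17
Reactants: 27 (2R,3R)-5,7-bis(benzyloxy)-2-[3,5-bis(benzyloxy)-4-methoxyphenyl]-3-(methoxymethoxy)chromane
Product: 28 (2R,3R)-5,7-bis(benzyloxy)-2-[3,5-bis(benzyloxy)-4-methoxyphenyl]chroman-3-ol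
Conditions: conc. HCl (cat.), MeOH/THF, 40 °C
Reagents that add atoms: none
Why: Acid-catalysed acetal exchange with methanol removes the methoxymethyl group; with all phenols benzylated, the chroman should not open at C2 under these mild conditions.

Step 18
Reactants: 28 (2R,3R)-5,7-bis(benzyloxy)-2-[3,5-bis(benzyloxy)-4-methoxyphenyl]chroman-3-ol; 29 3,4,5-tris(benzyloxy)benzoic acid
Product: 30 (2R,3R)-5,7-bis(benzyloxy)-2-[3,5-bis(benzyloxy)-4-methoxyphenyl]chroman-3-yl 3,4,5-tris(benzyloxy)benzoate
Conditions: DCC, DMAP, CH2Cl2, rt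
Reagents that add atoms: none
Why: Steglich esterification; the acylpyridinium intermediate acylates the hindered axial C3 hydroxyl without disturbing either stereocentre.

Step 19
Reactants: 30 (2R,3R)-5,7-bis(benzyloxy)-2-[3,5-bis(benzyloxy)-4-methoxyphenyl]chroman-3-yl 3,4,5-tris(benzyloxy)benzoate
Product: 31 4'-O-methylepigallocatechin-3-O-gallate, (2R,3R)-5,7-dihydroxy-2-(3,5-dihydroxy-4-methoxyphenyl)chroman-3-yl 3,4,5-trihydroxybenzoate
Conditions: H2 (1 atm), Pd(OH)2/C, THF/MeOH, rt
Reagents that add atoms: none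
Why: Neutral hydrogenolysis of the seven benzyl ethers; the methyl ether, the ester and, under these mild conditions, the C2–O1 bond should remain.

## Compound list

1 | methyl gallate | COC(=O)c1cc(O)c(O)c(O)c1 | starting material
2 | methyl 3,5-dihydroxy-4-methoxybenzoate | COC(=O)c1cc(O)c(OC)c(O)c1 | intermediate
3 | methyl 3,5-bis(benzyloxy)-4-methoxybenzoate | COC(=O)c1cc(OCc2ccccc2)c(OC)c(OCc2ccccc2)c1 | intermediate
4 | [3,5-bis(benzyloxy)-4-methoxyphenyl]methanol | COc1c(OCc2ccccc2)cc(CO)cc1OCc2ccccc2 | intermediate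
5 | 3,5-bis(benzyloxy)-4-methoxybenzaldehyde | COc1c(OCc2ccccc2)cc(C=O)cc1OCc2ccccc2 | intermediate
6 | vinylmagnesium bromide | C=C[Mg]Br | starting material
7 | rac-1-[3,5-bis(benzyloxy)-4-methoxyphenyl]prop-2-en-1-ol | COc1c(OCc2ccccc2)cc(C(O)C=C)cc1OCc2ccccc2 | intermediate
8 | (S)-[3,5-bis(benzyloxy)-4-methoxyphenyl][(R)-oxiran-2-yl]methanol | COc1c(OCc2ccccc2)cc([C@H](O)[C@H]3CO3)cc1OCc2ccccc2 | intermediate
9 | tert-butyl{(S)-[3,5-bis(benzyloxy)-4-methoxyphenyl][(R)-oxiran-2-yl]methoxy}dimethylsilane | COc1c(OCc2ccccc2)cc([C@H](O[Si](C)(C)C(C)(C)C)[C@H]3CO3)cc1OCc2ccccc2 | intermediate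
10 | ethynyltrimethylsilane | C#C[Si](C)(C)C | starting material
11 | lithium (trimethylsilyl)acetylide (not isolated) | [Li+].[C-]#C[Si](C)(C)C | intermediate
12 | (1S,2R)-1-[3,5-bis(benzyloxy)-4-methoxyphenyl]-1-[(tert-butyldimethylsilyl)oxy]-5-(trimethylsilyl)pent-4-yn-2-ol | COc1c(OCc2ccccc2)cc([C@H](O[Si](C)(C)C(C)(C)C)[C@H](O)CC#C[Si](C)(C)C)cc1OCc2ccccc2 | intermediate
13 | tert-butyl{[(1S,2R)-1-[3,5-bis(benzyloxy)-4-methoxyphenyl]-2-(methoxymethoxy)-5-(trimethylsilyl)pent-4-yn-1-yl]oxy}dimethylsilane | COc1c(OCc2ccccc2)cc([C@H](O[Si](C)(C)C(C)(C)C)[C@H](OCOC)CC#C[Si](C)(C)C)cc1OCc2ccccc2 | intermediate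
14 | tert-butyl{[(1S,2R)-1-[3,5-bis(benzyloxy)-4-methoxyphenyl]-2-(methoxymethoxy)pent-4-yn-1-yl]oxy}dimethylsilane | COc1c(OCc2ccccc2)cc([C@H](O[Si](C)(C)C(C)(C)C)[C@H](OCOC)CC#C)cc1OCc2ccccc2 | intermediate
15 | lithium acetylide of 14 (not isolated) | COc1c(OCc2ccccc2)cc([C@H](O[Si](C)(C)C(C)(C)C)[C@H](OCOC)CC#[C-])cc1OCc2ccccc2.[Li+] | intermediate
16 | lithium (4R,5S)-5-[3,5-bis(benzyloxy)-4-methoxyphenyl]-5-[(tert-butyldimethylsilyl)oxy]-4-(methoxymethoxy)pent-1-yn-1-olate (not isolated) | COc1c(OCc2ccccc2)cc([C@H](O[Si](C)(C)C(C)(C)C)[C@H](OCOC)CC#C[O-])cc1OCc2ccccc2.[Li+] | intermediate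
17 | {[(4R,5S)-5-[3,5-bis(benzyloxy)-4-methoxyphenyl]-5-[(tert-butyldimethylsilyl)oxy]-4-(methoxymethoxy)pent-1-yn-1-yl]oxy}triisopropylsilane | COc1c(OCc2ccccc2)cc([C@H](O[Si](C)(C)C(C)(C)C)[C@H](OCOC)CC#CO[Si](C(C)C)(C(C)C)C(C)C)cc1OCc2ccccc2 | intermediate
18 | 3-ethoxycyclobut-2-en-1-one | CCOC1=CC(=O)C1 | starting material
19 | 3-(benzyloxy)cyclobut-2-en-1-one | O=C1C=C(OCc2ccccc2)C1 | intermediate
20 | 3-(benzyloxy)buta-1,3-dien-1-one, the vinylketene (not isolated) | O=C=CC(=C)OCc1ccccc1 | intermediate
21 | 4-[1-(benzyloxy)vinyl]-2-[(2R,3S)-3-[3,5-bis(benzyloxy)-4-methoxyphenyl]-3-[(tert-butyldimethylsilyl)oxy]-2-(methoxymethoxy)propyl]-3-[(triisopropylsilyl)oxy]cyclobut-2-en-1-one, both epimers at the ring CH (not isolated) | COc1c(OCc2ccccc2)cc([C@H](O[Si](C)(C)C(C)(C)C)[C@H](OCOC)CC3=C(O[Si](C(C)C)(C(C)C)C(C)C)C(C(=C)OCc2ccccc2)C3=O)cc1OCc2ccccc2 | intermediate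
22 | dienylketene with ketene and benzyloxyvinyl groups cis on the C8a=C8 double bond, O=C=C(chain)–C(OSi(i-Pr)3)=CH–C(OBn)=CH2 (not isolated) | COc1c(OCc2ccccc2)cc([C@H](O[Si](C)(C)C(C)(C)C)[C@H](OCOC)CC(=C=O)/C(O[Si](C(C)C)(C(C)C)C(C)C)=C\C(=C)OCc2ccccc2)cc1OCc2ccccc2 | intermediate
23 | 4-(benzyloxy)-6-[(2R,3S)-3-[3,5-bis(benzyloxy)-4-methoxyphenyl]-3-[(tert-butyldimethylsilyl)oxy]-2-(methoxymethoxy)propyl]-5-[(triisopropylsilyl)oxy]cyclohexa-3,5-dien-1-one, the keto tautomer of 24 (not isolated) | COc1c(OCc2ccccc2)cc([C@H](O[Si](C)(C)C(C)(C)C)[C@H](OCOC)CC3=C(O[Si](C(C)C)(C(C)C)C(C)C)C=C(OCc2ccccc2)CC3=O)cc1OCc2ccccc2 | intermediate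
24 | 5-(benzyloxy)-2-[(2R,3S)-3-[3,5-bis(benzyloxy)-4-methoxyphenyl]-3-[(tert-butyldimethylsilyl)oxy]-2-(methoxymethoxy)propyl]-3-[(triisopropylsilyl)oxy]phenol | COc1c(OCc2ccccc2)cc([C@H](O[Si](C)(C)C(C)(C)C)[C@H](OCOC)Cc3c(O)cc(OCc2ccccc2)cc3O[Si](C(C)C)(C(C)C)C(C)C)cc1OCc2ccccc2 | intermediate
25 | tert-butyl{(1S,2R)-1-[3,5-bis(benzyloxy)-4-methoxyphenyl]-3-{2,4-bis(benzyloxy)-6-[(triisopropylsilyl)oxy]phenyl}-2-(methoxymethoxy)propoxy}dimethylsilane | COc1c(OCc2ccccc2)cc([C@H](O[Si](C)(C)C(C)(C)C)[C@H](OCOC)Cc3c(OCc2ccccc2)cc(OCc2ccccc2)cc3O[Si](C(C)C)(C(C)C)C(C)C)cc1OCc2ccccc2 | intermediate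
26 | (1S,2R)-1-[3,5-bis(benzyloxy)-4-methoxyphenyl]-3-[2,4-bis(benzyloxy)-6-hydroxyphenyl]-2-(methoxymethoxy)propan-1-ol | COc1c(OCc2ccccc2)cc([C@H](O)[C@H](OCOC)Cc3c(OCc2ccccc2)cc(OCc2ccccc2)cc3O)cc1OCc2ccccc2 | intermediate
27 | (2R,3R)-5,7-bis(benzyloxy)-2-[3,5-bis(benzyloxy)-4-methoxyphenyl]-3-(methoxymethoxy)chromane | COc1c(OCc5ccccc5)cc([C@H]2Oc3cc(OCc5ccccc5)cc(OCc5ccccc5)c3C[C@H]2OCOC)cc1OCc5ccccc5 | intermediate
28 | (2R,3R)-5,7-bis(benzyloxy)-2-[3,5-bis(benzyloxy)-4-methoxyphenyl]chroman-3-ol | COc1c(OCc5ccccc5)cc([C@H]2Oc3cc(OCc5ccccc5)cc(OCc5ccccc5)c3C[C@H]2O)cc1OCc5ccccc5 | intermediate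
29 | 3,4,5-tris(benzyloxy)benzoic acid | OC(=O)c1cc(OCc2ccccc2)c(OCc2ccccc2)c(OCc2ccccc2)c1 | starting material
30 | (2R,3R)-5,7-bis(benzyloxy)-2-[3,5-bis(benzyloxy)-4-methoxyphenyl]chroman-3-yl 3,4,5-tris(benzyloxy)benzoate | COc1c(OCc5ccccc5)cc([C@H]2Oc3cc(OCc5ccccc5)cc(OCc5ccccc5)c3C[C@H]2OC(=O)c4cc(OCc5ccccc5)c(OCc5ccccc5)c(OCc5ccccc5)c4)cc1OCc5ccccc5 | intermediate
31 | 4'-O-methylepigallocatechin-3-O-gallate | COc1c(O)cc([C@H]2Oc3cc(O)cc(O)c3C[C@H]2OC(=O)c2cc(O)c(O)c(O)c2)cc1O | target

## Step count and uncertain steps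

Total step count: 19. Longest linear sequence: 18 steps (steps 1 to 11 and 13 to 19, from 1 to 31); step 12 is a one-step side branch.

**Step 13 (key step).**
- Risk: the vinylogous ester 19 is stabilised by push–pull conjugation and may open to the vinylketene only at temperatures where other processes compete. These are 1,3-silyl shift of the siloxyalkyne to a silylketene, acylation of the product phenol by the vinylketene, and ketene dimerisation.
- Fallback: ring A is brought in preformed and the annulation is given up, while the erythro chain and the endgame are kept. The detour sets out from 9 and returns at 25.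
  - Purchased 3,5-bis(benzyloxy)phenol is iodinated with N-iodosuccinimide to 3,5-bis(benzyloxy)-2-iodophenol F1.
  - F1 is silylated (i-Pr3SiCl, imidazole) to [3,5-bis(benzyloxy)-2-iodophenoxy]triisopropylsilane F2.
  - Iodine–magnesium exchange with i-PrMgCl·LiCl gives {2,4-bis(benzyloxy)-6-[(triisopropylsilyl)oxy]phenyl}magnesium chloride F3. Magnesium is chosen over lithium to avoid oxygen-to-carbon silyl migration.
  - CuI-catalysed opening of epoxide 9 at its CH2 carbon gives (1S,2R)-1-[3,5-bis(benzyloxy)-4-methoxyphenyl]-3-{2,4-bis(benzyloxy)-6-[(triisopropylsilyl)oxy]phenyl}-1-[(tert-butyldimethylsilyl)oxy]propan-2-ol F4.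
  - MOMCl and i-Pr2NEt convert F4 into 25.

**Step 11.**
- Risk: oxygen transfer to the acetylide may be incomplete, the ambident ynolate may be silylated on carbon to give a silylketene, and the siloxyalkyne may hydrolyse during isolation.
- Fallback: the ynolate is made by Kowalski ester homologation instead of acetylide oxidation. The detour sets out from 9 and returns at 16.
  - Methoxycarbonylation of the epoxide (CO, MeOH, Co2(CO)8, 3-hydroxypyridine) gives methyl (3R,4S)-4-[3,5-bis(benzyloxy)-4-methoxyphenyl]-4-[(tert-butyldimethylsilyl)oxy]-3-hydroxybutanoate F5.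
  - MOMCl and i-Pr2NEt give methyl (3R,4S)-4-[3,5-bis(benzyloxy)-4-methoxyphenyl]-4-[(tert-butyldimethylsilyl)oxy]-3-(methoxymethoxy)butanoate F6.
  - LiCHBr2 (from CH2Br2 and lithium 2,2,6,6-tetramethylpiperidide) converts F6 into lithium (4R,5S)-5-[3,5-bis(benzyloxy)-4-methoxyphenyl]-1,1-dibromo-5-[(tert-butyldimethylsilyl)oxy]-4-(methoxymethoxy)pent-1-en-2-olate F7.
  - n-BuLi then effects bromine–lithium exchange and 1,2-shift to ynolate 16, which is silylated as in step 11 to give 17.

**Step 16.**
- Risk: the benzylic oxygen, activated as the oxyphosphonium ion on a ring bearing a para methoxy group, may ionise before the phenol attacks. This would cause loss of stereochemical fidelity at C2 or elimination.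
- Fallback: reductive etherification, which sets C2 from C3 instead of by inversion. The detour sets out from 26 and returns at 27.
  - MnO2 oxidises the benzylic alcohol to (R)-1-[3,5-bis(benzyloxy)-4-methoxyphenyl]-3-[2,4-bis(benzyloxy)-6-hydroxyphenyl]-2-(methoxymethoxy)propan-1-one F8.
  - Et3SiH and BF3·OEt2 at −78 °C close O1–C2 by ionic hydrogenation. Hydride is delivered to the cyclic oxocarbenium ion anti to the C3 substituent, which gives the 2,3-cis chroman 27.

**Step 6.**
- Risk: the rate difference between the enantiomers of an aryl vinyl carbinol may be too small for a highly enriched epoxy alcohol at useful conversion. The Lewis acid may also open the epoxide, and at most half of 7 is usable.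
- Fallback: enantiopurity is secured on recovered alcohol, not on the product. The detour sets out from 7 and returns at 8.
  - A resolution with D-(−)-DIPT is run past half conversion and (R)-1-[3,5-bis(benzyloxy)-4-methoxyphenyl]prop-2-en-1-ol F9 is recovered.
  - F9 is epoxidised with the matched L-(+)-DIPT system to give 8.

**Step 12.**
- Risk: under acid, benzyl alcohol may open the strained ring of the vinylogous ester instead of exchanging the alkoxy group.
- Fallback: the detour sets out from 18 and returns at 19. Cold aqueous HCl hydrolyses 18 to cyclobutane-1,3-dione F10, which is O-benzylated under neutral Mitsunobu conditions (BnOH, PPh3, DIAD) to give 19.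

## Further compounds

F1 | step 13 | 3,5-bis(benzyloxy)-2-iodophenol | Oc1cc(OCc2ccccc2)cc(OCc2ccccc2)c1I
F2 | step 13 | [3,5-bis(benzyloxy)-2-iodophenoxy]triisopropylsilane | CC(C)[Si](Oc1cc(OCc2ccccc2)cc(OCc2ccccc2)c1I)(C(C)C)C(C)C
F3 | step 13 | {2,4-bis(benzyloxy)-6-[(triisopropylsilyl)oxy]phenyl}magnesium chloride | CC(C)[Si](Oc1cc(OCc2ccccc2)cc(OCc2ccccc2)c1[Mg]Cl)(C(C)C)C(C)C
F4 | step 13 | (1S,2R)-1-[3,5-bis(benzyloxy)-4-methoxyphenyl]-3-{2,4-bis(benzyloxy)-6-[(triisopropylsilyl)oxy]phenyl}-1-[(tert-butyldimethylsilyl)oxy]propan-2-ol | COc1c(OCc5ccccc5)cc([C@H](O[Si](C)(C)C(C)(C)C)[C@H](O)Cc3c(OCc5ccccc5)cc(OCc5ccccc5)cc3O[Si](C(C)C)(C(C)C)C(C)C)cc1OCc5ccccc5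
F5 | step 11 | methyl (3R,4S)-4-[3,5-bis(benzyloxy)-4-methoxyphenyl]-4-[(tert-butyldimethylsilyl)oxy]-3-hydroxybutanoate | COc1c(OCc2ccccc2)cc([C@H](O[Si](C)(C)C(C)(C)C)[C@H](O)CC(=O)OC)cc1OCc2ccccc2
F6 | step 11 | methyl (3R,4S)-4-[3,5-bis(benzyloxy)-4-methoxyphenyl]-4-[(tert-butyldimethylsilyl)oxy]-3-(methoxymethoxy)butanoate | COc1c(OCc2ccccc2)cc([C@H](O[Si](C)(C)C(C)(C)C)[C@H](OCOC)CC(=O)OC)cc1OCc2ccccc2
F7 | step 11 | lithium (4R,5S)-5-[3,5-bis(benzyloxy)-4-methoxyphenyl]-1,1-dibromo-5-[(tert-butyldimethylsilyl)oxy]-4-(methoxymethoxy)pent-1-en-2-olate | COc1c(OCc2ccccc2)cc([C@H](O[Si](C)(C)C(C)(C)C)[C@H](OCOC)CC([O-])=C(Br)Br)cc1OCc2ccccc2.[Li+]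
F8 | step 16 | (R)-1-[3,5-bis(benzyloxy)-4-methoxyphenyl]-3-[2,4-bis(benzyloxy)-6-hydroxyphenyl]-2-(methoxymethoxy)propan-1-one | COc1c(OCc5ccccc5)cc(C(=O)[C@H](OCOC)Cc3c(OCc5ccccc5)cc(OCc5ccccc5)cc3O)cc1OCc5ccccc5
F9 | step 6 | (R)-1-[3,5-bis(benzyloxy)-4-methoxyphenyl]prop-2-en-1-ol | COc1c(OCc2ccccc2)cc([C@H](O)C=C)cc1OCc2ccccc2
F10 | step 12 | cyclobutane-1,3-dione | O=C1CC(=O)C1
A1 | alternative 1 | (R)-3-[3,5-bis(benzyloxy)-4-methoxyphenyl]-3-[3,5-bis(benzyloxy)-2-vinylphenoxy]prop-1-en-2-yl 3,4,5-tris(benzyloxy)benzoate | COc1c(OCc5ccccc5)cc([C@@H](Oc3cc(OCc5ccccc5)cc(OCc5ccccc5)c3C=C)C(=C)OC(=O)c4cc(OCc5ccccc5)c(OCc5ccccc5)c(OCc5ccccc5)c4)cc1OCc5ccccc5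
A2 | alternative 1 | (R)-5,7-bis(benzyloxy)-2-[3,5-bis(benzyloxy)-4-methoxyphenyl]-2H-chromen-3-yl 3,4,5-tris(benzyloxy)benzoate | COc1c(OCc5ccccc5)cc([C@H]2Oc3cc(OCc5ccccc5)cc(OCc5ccccc5)c3C=C2OC(=O)c4cc(OCc5ccccc5)c(OCc5ccccc5)c(OCc5ccccc5)c4)cc1OCc5ccccc5
A3 | alternative 2 | (1R,2R)-1-[3,5-bis(benzyloxy)-4-methoxyphenyl]-3-[2,4-bis(benzyloxy)-6-bromophenyl]-2-(methoxymethoxy)propan-1-ol | COc1c(OCc5ccccc5)cc([C@@H](O)[C@H](OCOC)Cc3c(Br)cc(OCc5ccccc5)cc3OCc5ccccc5)cc1OCc5ccccc5
A4 | alternative 2 | (2R,3R)-5,7-bis(benzyloxy)-2-[3,5-bis(benzyloxy)-4-methoxyphenyl]-3-(methoxymethoxy)chromane | COc1c(OCc5ccccc5)cc([C@H]2Oc3cc(OCc5ccccc5)cc(OCc5ccccc5)c3C[C@H]2OCOC)cc1OCc5ccccc5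
A5 | alternative 3 | 4-(benzyloxy)-6-[(3R,4S)-4-[3,5-bis(benzyloxy)-4-methoxyphenyl]-4-[(tert-butyldimethylsilyl)oxy]-3-(methoxymethoxy)butyl]-2H-pyran-2-one | COc1c(OCc5ccccc5)cc([C@H](O[Si](C)(C)C(C)(C)C)[C@H](OCOC)CCc3cc(OCc5ccccc5)cc(=O)o3)cc1OCc5ccccc5
A6 | alternative 3 | 5-(benzyloxy)-2-[(2R,3S)-3-[3,5-bis(benzyloxy)-4-methoxyphenyl]-3-[(tert-butyldimethylsilyl)oxy]-2-(methoxymethoxy)propyl]benzene-1,3-diol | COc1c(OCc5ccccc5)cc([C@H](O[Si](C)(C)C(C)(C)C)[C@H](OCOC)Cc3c(O)cc(OCc5ccccc5)cc3O)cc1OCc5ccccc5
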